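At late times the first step, taken by itself, brings X and L to its balance, so what I wanted of each flask was that balance and the part of the way to it gone by the end.

    X ⇌ L (K1 = 0.38, k1 = 0.014 s⁻¹, Ea1 = 83.0 kJ mol⁻¹, ΔH1 = −54.0 kJ mol⁻¹)
    G + J ⇌ X + J, rate k2*[J]*[G] forward; the back reaction follows from the equilibrium constant (k2 = 8.2 M⁻¹ s⁻¹, Ea2 = 46.0 kJ mol⁻¹)
    Q + J ⇌ G + J, rate k3*[J]*[Q] forward; the back reaction follows from the equilibrium constant (K3 = 0.51, k3 = 27 M⁻¹ s⁻¹, Ea3 = 50.0 kJ mol⁻¹, ΔH3 = 6.00 kJ mol⁻¹)
    L + J ⇌ Q + J, rate k4*[J]*[L] forward; the back reaction follows from the equilibrium constant (K4 = 0.21, k4 = 47 M⁻¹ s⁻¹, Ea4 = 38.0 kJ mol⁻¹, ΔH4 = 5.00 kJ mol⁻¹)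
    J + L ⇌ J.L (K5 = 14 M⁻¹, k5 = 0.25 M⁻¹ s⁻¹, Ea5 = 51.0 kJ mol⁻¹, ΔH5 = 41.0 kJ mol⁻¹)
    (constants at 50 °C)

| flask | X | J | temperature | time | remark |
|---|---|---|---|---|---|
| south | 0.30 M | 0.54 mM | 50 °C | 80 s |  |
| south-east | 0.30 M | 0.54 mM | 65 °C | 80 s |  |
| north-west | 0.30 M | 0.54 mM | 35 °C | 80 s |  |
| south-west | 0.30 M | 0.54 mM |  | 80 s | at 35 °C until 1.0 min, from then on at 65 °C |

- what is said of L includes J.L
- the list of constants is for 50 °C, to be carried to other temperatures by the activation energies and enthalpies

- the flask with the highest amount of L, in percent of the X charged ("all alike" if they lie within 1.5 percentage points) (south / south-east / north-west / south-west / all alike)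
- final L, as a percentage of the X charged, in south
- final L, as a percentage of the X charged, in south-east
- final L, as a percentage of the X charged, in north-west
- final L, as a percentage of the X charged, in south-west

Carried by its enthalpy, the equilibrium constant of the first step went from 1.01 at 35 °C through 0.38 at 50 °C to 0.156 at 65 °C, which puts L at balance, counting X and L alone, at fractions of the charge of 0.503, 0.275 and 0.135. I worked with the fraction left and not the fraction made: the gap to balance falls as the exponential of minus time times the closing rate (the relaxation rate), which is the forward constant of the first step plus its backward one, and in south-east that closing rate was 0.409 s⁻¹. Over 80 s south-east kept hardly any of its gap, which is thermodynamic control, so I reckoned its L at 0.135. South, with a closing rate of 0.0508 s⁻¹, kept 0.0171 of its gap, which gave 0.271. North-west, with 0.006191 s⁻¹, kept 0.609, which is kinetic control and gave 0.196. These figures stand before any loss to Q and G, which I did not reckon.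

The forecast named south and gave 25.7% for south, 13% for south-east, 16.8% for north-west and 13.2% for south-west, holding that “north-west is kinetically limited”; its figures for south and north-west lie below mine.

South held the most L, 24.7%, with 17.1% in north-west, 13.0% in south-east and 12.9% in south-west. South's L left the forecast's range when the backward run from L to X was struck out, reaching 55.8%. South-west held 13.7% of L at 60.0 s; its hot stage of 20.0 s at the closing rate of 0.409 s⁻¹ reckons to 2.81 × 10⁻⁴ of the gap left, and it ended with 12.9%, close to the 13.0% of south-east.

(The constants used here are invented; the result is computed.)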